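## The problem

Atom labels used throughout: ring A is the cyclopentane C1 (carbinol carbon), C2, C3, C4, C5; C6 is the acetoxymethyl carbon on C1; the chain on C4 is C7 (with its methyl), C8, C9, C10, C11; ring B is the cyclopentenone C1′ (bonded to C5), C2′ (C=O), C3′, C4′, C5′ (with its methyl).

The target 32 consists of two five-membered rings joined only by the single bond C5–C1′: ring A carries the quaternary carbinol C1, the (Z)-6-methylhepta-2,5-dien-2-yl chain on C4 and ring B on C5, and ring B is a 5-methylcyclopent-2-enone bound through its α-carbon. Five stereocentres must be set (C1 R, C4 R, C5 S, C1′ S, C5′ R): on ring A the C4 chain, ring B and C6 are mutually cis and the hydroxyl is trans to them, and on ring B the C5′ methyl is cis to ring A. The C4/C5 pair can be fixed by a ring and C1 can then be read from the shape of that ring system, but C1′ and C5′ lie across a freely rotating bond and need their own source of control. Two centres sit in the less stable arrangement and become base-labile once their carbonyl neighbours exist: C1′ (α to the enone, cis to the C5′ methyl) and C4 (α to a C7 ketone if the chain is made by olefination). The C7=C8 alkene must be Z and is part of a skipped diene that tolerates neither oxidants nor strong acid, so all oxidation of the skeleton must come before it, and the primary acetate beside a free tertiary alcohol must come last. The enabling feature is that C4 and C5 carry C7 and C1′ cis, and C1′ is bonded to the C2′ carbonyl. C4, C5, C1′, C2′ and C7 can therefore be drawn as a cis-fused cyclopentanone with one extra C7–C2′ bond, which is ring A fused to the cyclopentenone of an intramolecular Pauson–Khand reaction (alkyne methyl = C7 methyl, CO carbon = C2′). Cutting that extra bond afterwards by oxygen insertion leaves an oxygen on C7 and an acyl carbon at C2′, the two handles needed for the chain and for ring B.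

## Retrosynthesis

**Acetate and diol (32 ⇒ 31 ⇒ 30).** The C6 O–acyl bond and the ketal are cut. The acetate cannot survive an ylide, an amide base or a Grignard reagent, so it is put on last, and the 1,2-diol of 31 is carried as the acetonide 30. The forward steps ask only for mild acid and a primary-selective acetylation that does not enolise C1′.

**Ring B (30 ⇒ 29).** The C3′=C4′ bond is cut by ring-closing metathesis. Against an aldol or a cationic closure, metathesis is neutral and never passes through an enol(ate) at C1′. The precursor 29 is an acyclic dienone with both ring B stereocentres already in place. The closure must be faster than any metathesis at the two trisubstituted chain alkenes.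

**Vinyl ketone (29 ⇒ 28 ⇒ 26).** The C2′–C3′ bond is cut back to vinylmagnesium bromide 3 and the Weinreb amide 28 of acid 26. This keeps C2′ at the acid oxidation level delivered by the next cut. The forward reaction must achieve acyl substitution at a crowded carbonyl without touching C1′.

**C1′–C5′ (26 ⇒ 23).** The C1′–C5′ bond is cut by an Ireland–Claisen rearrangement of the ester 23 formed from the C2′ acid and (S,E)-pent-3-en-2-ol 18. Both new centres are then set by the alcohol's configuration and the ketene acetal geometry, independently of ring A. The neighbouring option, alkylating the enolate of the bicyclic lactone, would add from the convex face and give the wrong C1′ epimer. The precursor loses two stereocentres and is a simple ester. The forward reaction needs an (E)-silyl ketene acetal and a chair transition state.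

**C7=C8 (23 ⇒ 19 + 21).** The trisubstituted alkene is cut by a Wittig reaction between methyl ketone 19 and the ylide from phosphonium salt 21 (from bromide 20). This uses the C7 oxygen as a carbonyl, and a non-stabilised ylide should place its substituent cis to the larger ketone substituent, which is the Z isomer. Carbometalation of a C7≡C8 alkyne would give the E isomer. The forward reaction must be Z-selective and must not epimerise C4.

**Keto ester (19 ⇒ 17 + 18; 17 ⇒ 15).** The ester C–O bond is cut to keto acid 17, and 17 is traced to lactone 15 by reclosing C7–O–C2′. The lactone masks both handles at once during the work at C1. The forward step is saponification with oxidation of C7 in the same pot.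

**C1 carbinol (15 ⇒ 14 ⇒ 13 ⇒ 12 ⇒ 11 ⇒ 10).** The two C–O bonds at C1/C6 are cut back to an exocyclic methylene 13, then to ketone 12 and silyl ether 10. Adding a C6 nucleophile to ketone 12 would attack from the convex face and give the wrong C1 epimer. Dihydroxylation of the methylene from that same face gives the right one. Doing this on the lactone means only one alkene is present and the cis-fused bicycle supplies the facial bias.

**Oxygen insertion and ring fusion (10 ⇒ 9 ⇒ 8).** The C7–O bond is cut by reconnecting C7 to C2′ (Baeyer–Villiger transform), giving cyclopentanone 9, and the C4–H and C7–H bonds are cut to enone 8. Hydrogenation of the bicyclic enone can only give the cis ring fusion, which is the cis C4/C5 relationship of ring A.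

**Key cut (8 ⇒ 6).** The C4–C5, C1′–C2′ and C7–C2′ bonds are cut together, as a Pauson–Khand reaction of the 1,6-enyne 6 with CO. Two rings and three skeletal bonds are traded for a linear enyne with one stereocentre. The forward reaction must place the C1 silyl ether exo so that C5 follows from the (R)-carbinol.

**Enyne (6 ⇒ 5 ⇒ 4 ⇒ 2 + 3 ⇒ 1).** The Si–O bond and the C1–C5 bond are cut: silylation of (R)-alcohol 5, kinetic resolution of racemic 4, and vinyl Grignard addition to aldehyde 2 from hex-4-yn-1-ol 1.

## Roads not taken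

**Alternative 1:** The cut removes the three ring B bonds C1′–C2′, C2′–C3′ and C4′–C5′ at once, leaving a (Z)-prop-1-enyl group on C5 of a finished ring A (A1, with phenylthio in place of the C6 acetoxy group), ethyne and CO. The forward key step is an intermolecular Pauson–Khand reaction of A1 with the Co2(CO)6 complex of ethyne to give A2.
- Merits: ring B is made in one step from the simplest alkyne. The Z alkene maps stereospecifically onto the cis C1′/C5′ pair without any enolate. The sulfide can bind cobalt and steer the CO carbon next to C1′.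
- Weak points: intermolecular reactions of unstrained, acyclic 1,2-disubstituted alkenes are sluggish. The face of the propenyl group that reacts (and so both new centres relative to ring A) depends only on the geometry of a sulfide chelate. The chain alkenes can compete. Sulfur must afterwards be exchanged for acetate next to a tertiary alcohol, an enone and a skipped diene. A1 itself still needs ring A with three stereocentres.
- Comparison: this road sets the cis C1′/C5′ relationship better than the chosen plan and has a shorter ring B end game. The chosen plan offers a much more dependable cycloaddition class (intramolecular, internal alkyne) and reagent control of C1′/C5′ in the rearrangement 23 → 26.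

**Alternative 2:** The cut is the C1–C2 bond, leaving an acyclic iodo ketone A3 (PMB-protected C6, ring B as its saturated ketal). The forward key step is iodine–lithium exchange with tert-butyllithium and attack of C2 on the C1 ketone to give A4.
- Merits: the quaternary carbinol with C6 attached is formed in one step, which would spare the five steps that adjust C1 in the chosen route (8–12).
- Weak points: A3 holds four stereocentres (C4, C5, C1′, C5′) that must be made without any ring to lean on. C5 sits between a ketone and ring B and is epimerisable. An α-alkoxy ketone is exposed to an alkyllithium, so enolisation and direct addition compete. The face of the ketone attacked has no secure control. The enone must later be regenerated from the ketal by desaturation next to the labile C1′.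
- Comparison: this road is shorter at C1 but moves the stereochemical burden to acyclic chemistry. The chosen plan sets C4/C5 by hydrogenating a bicyclic enone and C1 by a convex-face dihydroxylation.

**Alternative 3:** The cut is the C4′–C5′ bond, leaving a cross-conjugated dienone A5 with a trimethylsilyl group on C4′. The forward key step is an FeCl3-promoted conrotatory 4π closure with loss of the silyl group and protonation at C1′, giving A6, which is the same compound as 30 of the chosen route.
- Merits: it is the most direct route to ring B, would replace steps 17–20 and arrive two steps from the target. Silicon fixes the alkene at C3′=C4′, and kinetic protonation anti to the new methyl would favour the cis product.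
- Weak points: the sense of conrotation decides C5′ and is governed only by the remote ring A centres. A pentadienyl cation generated next to the electron-rich C7=C8 and C10=C11 alkenes invites cation–olefin cyclisation, and the Lewis acid threatens the acetonide. The protonation face at C1′ is not assured. A5 needs an α-ethylidene ketone of defined geometry.
- Comparison: this road is clearly shorter. The chosen plan spends about three more steps to get reagent-controlled C1′/C5′ and a neutral ring closure.

Key step: step 5

Assumption: the C7 configuration of 9–16 (drawn as formed by syn addition of hydrogen) has no bearing on the route, because C7 becomes a carbonyl carbon in 17.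

## Route

Step 1
Reactants: 1 hex-4-yn-1-ol
Product: 2 hex-4-ynal
Conditions: Dess–Martin periodinane, CH2Cl2, 0 °C to rt
Reagents that add atoms: none
Why: Dess–Martin oxidation of a primary alcohol stops at the aldehyde under neutral conditions and leaves the internal alkyne alone; the volatile aldehyde would be used directly.

Step 2
Reactants: 2 hex-4-ynal; 3 vinylmagnesium bromide
Product: 4 rac-oct-1-en-6-yn-3-ol
Conditions: THF, −78 to 0 °C; aq. NH4Cl
Reagents that add atoms: none
Why: Grignard 1,2-addition to an unhindered aldehyde; the carbinol centre is formed racemic and is resolved in step 3.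

Step 3
Reactants: 4 rac-oct-1-en-6-yn-3-ol
Product: 5 (R)-oct-1-en-6-yn-3-ol
Conditions: Ti(OiPr)4, L-(+)-diisopropyl tartrate, t-BuOOH (0.6 equiv), 4 Å molecular sieves, CH2Cl2, −20 °C
Reagents that add atoms: none
Why: Sharpless kinetic resolution: with the L-(+)-tartrate the (S)-enantiomer of a 1-alken-3-ol is epoxidised much faster, so the (R)-alcohol should be recovered in high enantiomeric purity once slightly more than half of 4 has reacted; the internal alkyne is inert to the titanium peroxide.

Step 4
Reactants: 5 (R)-oct-1-en-6-yn-3-ol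
Product: 6 (R)-tert-butyldimethyl(oct-1-en-6-yn-3-yloxy)silane
Conditions: t-BuMe2SiCl, imidazole, DMF, rt
Reagents that add atoms: tert-butyldimethylsilyl chloride, CC(C)(C)[Si](C)(C)Cl
Why: Standard silylation of a secondary alcohol; the bulky ether is the group that will direct the cycloaddition and it survives cobalt, hydrogenation and peracid.

Step 5
Reactants: 6 (R)-tert-butyldimethyl(oct-1-en-6-yn-3-yloxy)silane
Product: 8 (5R,6R)-6-[(tert-butyldimethylsilyl)oxy]-2-methylbicyclo[3.3.0]oct-1-en-3-one, via hexacarbonyldicobalt alkyne complex 7 (not isolated)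
Conditions: Co2(CO)8 (1.1 equiv), CH2Cl2, rt; then N-methylmorpholine N-oxide, 0 °C to rt
Reagents that add atoms: dicobalt octacarbonyl, O=C=[Co](=C=O)(=C=O)(=C=O)[Co](=C=O)(=C=O)(=C=O)=C=O (one CO, [C-]#[O+], becomes C2′=O)
Why: The alkyne of 6 binds Co2(CO)8 with loss of two CO to give complex 7; N-oxide-induced loss of a further CO opens a site on cobalt for the tethered vinyl group, which inserts into the Co–C4 bond (forming C4–C5), after which CO insertion (C1′–C2′) and reductive elimination (C7–C2′) release enone 8. The closest known reaction type is the amine N-oxide-promoted intramolecular Pauson–Khand reaction of 1,6-enynes that carry an internal alkyne and an allylic silyloxy group. Ring A closes as the tether ring in the alkene-insertion step (a 5-exo closure onto the complexed alkyne carbon C4), and the cyclopentenone closes by the [2+2+1] union of C7, C4, C5, C1′ and the CO carbon C2′. The one new stereocentre, C5, is controlled by the C1 silyl ether: in the cobaltacycle-forming step the silyloxy group should take the exo (convex) position, away from the Co2 cluster, which puts H5 cis to the C1 oxygen and, from the (R)-carbinol, gives the C5 configuration of the target. Regiochemistry is fixed by the tether, so the methyl necessarily ends on C7 and the CO carbon becomes C2′. The selectivity needed is exo over endo placement of the C1 substituent; it rests on the bulk of the silyl ether and is helped by running the promoted reaction at or below room temperature. Any C5 epimer is a diastereomer at this stage and must be removed by chromatography before C1 is oxidised in step 9, since it would otherwise lead into the enantiomeric series. The allylic C–O bond is not propargylic and cannot ionise from the cobalt complex.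

Step 6
Reactants: 8 (5R,6R)-6-[(tert-butyldimethylsilyl)oxy]-2-methylbicyclo[3.3.0]oct-1-en-3-one
Product: 9 (1R,2R,5R,6R)-6-[(tert-butyldimethylsilyl)oxy]-2-methylbicyclo[3.3.0]octan-3-one
Conditions: H2 (1 atm), 10% Pd/C, EtOAc, rt
Reagents that add atoms: none
Why: Heterogeneous hydrogenation adds both hydrogens from the H5 face because a trans-fused bicyclo[3.3.0]octane is prohibitively strained, so C4–H comes out cis to C5–H (the cis C4/C5 relationship of ring A) and C7–H cis to both. The silyl ether is homoallylic, not allylic, and should not be hydrogenolysed.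

Step 7
Reactants: 9 (1R,2R,5R,6R)-6-[(tert-butyldimethylsilyl)oxy]-2-methylbicyclo[3.3.0]octan-3-one
Product: 10 (1R,4aR,5R,7aR)-5-[(tert-butyldimethylsilyl)oxy]-1-methylhexahydrocyclopenta[c]pyran-3(1H)-one
Conditions: mCPBA, CH2Cl2, 0 °C to rt
Reagents that add atoms: 3-chloroperoxybenzoic acid, O=C(OO)c1cccc(Cl)c1
Why: Baeyer–Villiger oxidation: the secondary carbon C7 migrates in preference to the primary C1′ and with retention, so oxygen is inserted into the temporary C7–C2′ bond and C2′ stays an acyl carbon on C1′. No alkene is present to compete.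

Step 8
Reactants: 10 (1R,4aR,5R,7aR)-5-[(tert-butyldimethylsilyl)oxy]-1-methylhexahydrocyclopenta[c]pyran-3(1H)-one
Product: 11 (1R,4aR,5R,7aR)-5-hydroxy-1-methylhexahydrocyclopenta[c]pyran-3(1H)-one
Conditions: HF·pyridine, THF, 0 °C to rt
Reagents that add atoms: none
Why: Fluoride cleavage of the secondary silyl ether under non-basic conditions that keep the lactone closed; the freed C1 hydroxyl is trans to the C1′ arm and cannot translactonise.

Step 9
Reactants: 11 (1R,4aR,5R,7aR)-5-hydroxy-1-methylhexahydrocyclopenta[c]pyran-3(1H)-one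
Product: 12 (1R,4aR,7aR)-1-methylhexahydrocyclopenta[c]pyran-3,5-dione
Conditions: Dess–Martin periodinane, CH2Cl2, rt
Reagents that add atoms: none
Why: Neutral Dess–Martin oxidation of the secondary alcohol; the C1 centre has done its work (control of C5) and is erased here, while the α-centre C5 is not exposed to base.

Step 10
Reactants: 12 (1R,4aR,7aR)-1-methylhexahydrocyclopenta[c]pyran-3,5-dione
Product: 13 (1R,4aR,7aR)-1-methyl-5-methylidenehexahydrocyclopenta[c]pyran-3(1H)-one
Conditions: Zn, CH2Br2, TiCl4, THF/CH2Cl2, 0 °C to rt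
Reagents that add atoms: dibromomethane, BrCBr
Why: Lombardo methylenation: the non-basic zinc/titanium methylene reagent converts ketones but not lactones and does not enolise, so C5 (α to the ketone) keeps its configuration.

Step 11
Reactants: 13 (1R,4aR,7aR)-1-methyl-5-methylidenehexahydrocyclopenta[c]pyran-3(1H)-one
Product: 14 (1R,4aR,5R,7aR)-5-hydroxy-5-(hydroxymethyl)-1-methylhexahydrocyclopenta[c]pyran-3(1H)-one
Conditions: OsO4 (2 mol%), N-methylmorpholine N-oxide, acetone/H2O, rt
Reagents that add atoms: N-methylmorpholine N-oxide, C[N+]1([O-])CCOCC1; water, O (OsO4, O=[Os](=O)(=O)=O, is the catalytic oxygen carrier)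
Why: Catalytic OsO4 syn-dihydroxylation of the only alkene; the oxidant should approach the exocyclic C1=C6 bond from the convex face of the cis-fused bicycle (the H4/H5 face, anti to the C1′ methylene on C5), which puts the C1 hydroxyl trans and C6 cis to the C5 substituent, i.e. C1 (R) as in the target.

Step 12
Reactants: 14 (1R,4aR,5R,7aR)-5-hydroxy-5-(hydroxymethyl)-1-methylhexahydrocyclopenta[c]pyran-3(1H)-one
Product: 15 (1R,4aR,5R,7aR)-1,2',2'-trimethylhexahydrospiro[cyclopenta[c]pyran-5,4'-[1,3]dioxolan]-3(1H)-one
Conditions: 2,2-dimethoxypropane, pyridinium p-toluenesulfonate (cat.), CH2Cl2, rt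
Reagents that add atoms: 2,2-dimethoxypropane, COC(C)(C)OC
Why: Acid-catalysed ketal exchange ties the primary and tertiary hydroxyls into a dioxolane that withstands hydroxide, ylide, amide base and Grignard reagent. Any acyl migration of the lactone onto the C6 oxygen is reversible here and is drained back, because only the free 1,2-diol can be ketalised.

Step 13
Reactants: 15 (1R,4aR,5R,7aR)-1,2',2'-trimethylhexahydrospiro[cyclopenta[c]pyran-5,4'-[1,3]dioxolan]-3(1H)-one
Product: 17 2-[(5R,6R,7R)-7-acetyl-2,2-dimethyl-1,3-dioxaspiro[4.4]nonan-6-yl]acetic acid, via lithium hydroxy carboxylate 16 (not isolated)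
Conditions: LiOH, THF/H2O, rt; then NaHCO3, KBr (cat.), TEMPO (cat.), NaOCl, 0 °C; then aq. HCl to pH 4, 0 °C
Reagents that add atoms: lithium hydroxide, [Li+].[OH-]
Why: Saponification opens the δ-lactone to hydroxy carboxylate 16, which cannot relactonise while basic; nitroxyl-catalysed hypochlorite oxidation of the C7 carbinol in the same pot removes the lactonisation partner, so acidification should give the open keto acid. The temporary bridge is now fully excised: C7 is a methyl ketone and C2′ a carboxylic acid.

Step 14
Reactants: 17 2-[(5R,6R,7R)-7-acetyl-2,2-dimethyl-1,3-dioxaspiro[4.4]nonan-6-yl]acetic acid; 18 (S,E)-pent-3-en-2-ol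
Product: 19 (2S,3E)-pent-3-en-2-yl 2-[(5R,6R,7R)-7-acetyl-2,2-dimethyl-1,3-dioxaspiro[4.4]nonan-6-yl]acetate
Conditions: N,N'-dicyclohexylcarbodiimide, 4-(dimethylamino)pyridine (cat.), CH2Cl2, 0 °C to rt
Reagents that add atoms: none
Why: Steglich esterification acylates the secondary allylic alcohol under neutral conditions without touching its stereocentre or alkene geometry and without enolising the methyl ketone.

Step 15
Reactants: 20 5-bromo-2-methylpent-2-ene
Product: 21 (4-methylpent-3-en-1-yl)triphenylphosphonium bromide
Conditions: PPh3, MeCN, reflux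
Reagents that add atoms: triphenylphosphine, c1ccc(cc1)P(c1ccccc1)c1ccccc1
Why: SN2 quaternisation of triphenylphosphine by a primary bromide.

Step 16
Reactants: 19 (2S,3E)-pent-3-en-2-yl 2-[(5R,6R,7R)-7-acetyl-2,2-dimethyl-1,3-dioxaspiro[4.4]nonan-6-yl]acetate; 21 (4-methylpent-3-en-1-yl)triphenylphosphonium bromide
Product: 23 (2S,3E)-pent-3-en-2-yl 2-[(5R,6R,7R)-2,2-dimethyl-7-[(2Z)-6-methylhepta-2,5-dien-2-yl]-1,3-dioxaspiro[4.4]nonan-6-yl]acetate, via phosphorus ylide 22 (not isolated)
Conditions: 21, KN(SiMe3)2, THF, −78 to 0 °C; then 19, −78 °C to rt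
Reagents that add atoms: none
Why: Wittig olefination with a salt-free non-stabilised ylide: in the kinetically formed oxaphosphetane the ylide substituent should sit cis to the larger ketone substituent (ring carbon C4, not the methyl), which is the Z alkene (C4 and C9 cis). The ester is far less electrophilic than the ketone, and adding the ketone cold limits enolisation toward C4.

Step 17
Reactants: 23 (2S,3E)-pent-3-en-2-yl 2-[(5R,6R,7R)-2,2-dimethyl-7-[(2Z)-6-methylhepta-2,5-dien-2-yl]-1,3-dioxaspiro[4.4]nonan-6-yl]acetate
Product: 26 (2S,3R,4E)-2-[(5R,6S,7R)-2,2-dimethyl-7-[(2Z)-6-methylhepta-2,5-dien-2-yl]-1,3-dioxaspiro[4.4]nonan-6-yl]-3-methylhex-4-enoic acid, via silyl ketene acetal 24 (not isolated), via trimethylsilyl ester 25 (not isolated)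
Conditions: LiN(iPr)2, Me3SiCl, Et3N, THF, −78 °C; then rt to 60 °C; then H2O
Reagents that add atoms: none
Why: Ireland–Claisen rearrangement: kinetic deprotonation in THF without a polar additive should give the (E)-silyl ketene acetal 24, and a chair transition state with the carbinol methyl of the (S,E)-pentenyl group equatorial transfers chirality to C5′ (R), forms the anti C1′/C5′ relationship (C1′ S) and leaves an (E)-propenyl group. Both new centres are set by the ester alcohol and the enolate geometry and not by ring A; the skipped diene and the acetonide are inert to the amide base at −78 °C.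

Step 18
Reactants: 26 (2S,3R,4E)-2-[(5R,6S,7R)-2,2-dimethyl-7-[(2Z)-6-methylhepta-2,5-dien-2-yl]-1,3-dioxaspiro[4.4]nonan-6-yl]-3-methylhex-4-enoic acid
Product: 28 (2S,3R,4E)-2-[(5R,6S,7R)-2,2-dimethyl-7-[(2Z)-6-methylhepta-2,5-dien-2-yl]-1,3-dioxaspiro[4.4]nonan-6-yl]-N-methoxy-N,3-dimethylhex-4-enamide, via acid chloride 27 (not isolated)
Conditions: 1-chloro-N,N,2-trimethylprop-1-en-1-amine, CH2Cl2, 0 °C; then MeNHOMe·HCl, pyridine, 0 °C to rt
Reagents that add atoms: N,O-dimethylhydroxylamine hydrochloride, CNOC.Cl
Why: Weinreb amide formation through the acid chloride: the α-chloroenamine converts the hindered acid into its chloride without liberating HCl (acetonide and alkenes are safe), and the small, weakly basic hydroxylamine then acylates without ketene formation, so C1′ should not epimerise.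

Step 19
Reactants: 28 (2S,3R,4E)-2-[(5R,6S,7R)-2,2-dimethyl-7-[(2Z)-6-methylhepta-2,5-dien-2-yl]-1,3-dioxaspiro[4.4]nonan-6-yl]-N-methoxy-N,3-dimethylhex-4-enamide; 3 vinylmagnesium bromide
Product: 29 (4S,5R,6E)-4-[(5R,6S,7R)-2,2-dimethyl-7-[(2Z)-6-methylhepta-2,5-dien-2-yl]-1,3-dioxaspiro[4.4]nonan-6-yl]-5-methylocta-1,6-dien-3-one
Conditions: THF, 0 °C; poured into cold 1 M aq. HCl
Reagents that add atoms: none
Why: Weinreb ketone synthesis: the magnesium chelate of the tetrahedral adduct holds until work-up, so only one vinyl group is added and no enolisable ketone meets the Grignard reagent. The acidic inverse quench protonates the released hydroxylamine before it can add to the enone.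

Step 20
Reactants: 29 (4S,5R,6E)-4-[(5R,6S,7R)-2,2-dimethyl-7-[(2Z)-6-methylhepta-2,5-dien-2-yl]-1,3-dioxaspiro[4.4]nonan-6-yl]-5-methylocta-1,6-dien-3-one
Product: 30 (4R,5S)-5-[(5R,6S,7R)-2,2-dimethyl-7-[(2Z)-6-methylhepta-2,5-dien-2-yl]-1,3-dioxaspiro[4.4]nonan-6-yl]-4-methylcyclopent-2-en-1-one
Conditions: second-generation Grubbs catalyst RuCl2(=CHPh)(H2IMes)(PCy3) (5 mol%), CH2Cl2, 40 °C
Reagents that add atoms: none
Why: Ring-closing metathesis: the catalyst loads on the 1,2-disubstituted propenyl group and closes the five-membered ring onto the vinyl ketone with loss of propene, while the two trisubstituted chain alkenes react far more slowly and would have to form larger or more hindered rings. The conditions are neutral, so the cis C1′/C5′ pair from step 17 should be carried into the enone unchanged.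

Step 21
Reactants: 30 (4R,5S)-5-[(5R,6S,7R)-2,2-dimethyl-7-[(2Z)-6-methylhepta-2,5-dien-2-yl]-1,3-dioxaspiro[4.4]nonan-6-yl]-4-methylcyclopent-2-en-1-one
Product: 31 (4R,5S)-5-[(1S,2R,5R)-2-hydroxy-2-(hydroxymethyl)-5-[(2Z)-6-methylhepta-2,5-dien-2-yl]cyclopentyl]-4-methylcyclopent-2-en-1-one
Conditions: AcOH/THF/H2O (3:1:1), 40 °C
Reagents that add atoms: none
Why: Mild acid hydrolysis of the dioxolane; under these conditions neither enolisation at C1′ nor hydration or migration of the trisubstituted alkenes is expected.

Step 22
Reactants: 31 (4R,5S)-5-[(1S,2R,5R)-2-hydroxy-2-(hydroxymethyl)-5-[(2Z)-6-methylhepta-2,5-dien-2-yl]cyclopentyl]-4-methylcyclopent-2-en-1-one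
Product: 32 [(1R,2S,3R)-1-hydroxy-3-[(2Z)-6-methylhepta-2,5-dien-2-yl]-2-[(1S,5R)-5-methyl-2-oxocyclopent-3-en-1-yl]cyclopentyl]methyl acetate
Conditions: Ac2O, pyridine, CH2Cl2, 0 °C
Reagents that add atoms: acetic anhydride, CC(=O)OC(C)=O
Why: Acetylation discriminates cleanly between the primary C6 hydroxyl and the hindered tertiary C1 hydroxyl; pyridine at 0 °C is too weak a base to enolise the cyclopentenone toward C1′.

## Compound list

1 | hex-4-yn-1-ol | CC#CCCCO | starting material
2 | hex-4-ynal | CC#CCCC=O | intermediate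
3 | vinylmagnesium bromide | C=C[Mg]Br | starting material
4 | rac-oct-1-en-6-yn-3-ol | C=CC(O)CCC#CC | intermediate
5 | (R)-oct-1-en-6-yn-3-ol | C=C[C@H](O)CCC#CC | intermediate
6 | (R)-tert-butyldimethyl(oct-1-en-6-yn-3-yloxy)silane | C=C[C@H](O[Si](C)(C)C(C)(C)C)CCC#CC | intermediate
7 | hexacarbonyldicobalt complex of the alkyne of 6 | C=C[C@H](O[Si](C)(C)C(C)(C)C)CCC12[Co]3(=C=O)(=C=O)(=C=O)[Co]1(=C=O)(=C=O)(=C=O)C23C | intermediate
8 | (5R,6R)-6-[(tert-butyldimethylsilyl)oxy]-2-methylbicyclo[3.3.0]oct-1-en-3-one | CC1=C2CC[C@@H](O[Si](C)(C)C(C)(C)C)[C@@H]2CC1=O | intermediate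
9 | (1R,2R,5R,6R)-6-[(tert-butyldimethylsilyl)oxy]-2-methylbicyclo[3.3.0]octan-3-one | CC(C)(C)[Si](C)(C)O[C@@H]1CC[C@@H]2[C@H]1CC(=O)[C@@H]2C | intermediate
10 | (1R,4aR,5R,7aR)-5-[(tert-butyldimethylsilyl)oxy]-1-methylhexahydrocyclopenta[c]pyran-3(1H)-one | CC(C)(C)[Si](C)(C)O[C@@H]1CC[C@@H]2[C@H]1CC(=O)O[C@@H]2C | intermediate
11 | (1R,4aR,5R,7aR)-5-hydroxy-1-methylhexahydrocyclopenta[c]pyran-3(1H)-one | O[C@@H]1CC[C@@H]2[C@H]1CC(=O)O[C@@H]2C | intermediate
12 | (1R,4aR,7aR)-1-methylhexahydrocyclopenta[c]pyran-3,5-dione | O=C1CC[C@@H]2[C@H]1CC(=O)O[C@@H]2C | intermediate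
13 | (1R,4aR,7aR)-1-methyl-5-methylidenehexahydrocyclopenta[c]pyran-3(1H)-one | C=C1CC[C@@H]2[C@H]1CC(=O)O[C@@H]2C | intermediate
14 | (1R,4aR,5R,7aR)-5-hydroxy-5-(hydroxymethyl)-1-methylhexahydrocyclopenta[c]pyran-3(1H)-one | OC[C@@]1(O)CC[C@@H]2[C@H]1CC(=O)O[C@@H]2C | intermediate
15 | (1R,4aR,5R,7aR)-1,2',2'-trimethylhexahydrospiro[cyclopenta[c]pyran-5,4'-[1,3]dioxolan]-3(1H)-one | CC1(C)OC[C@@]2(O1)CC[C@@H]3[C@H]2CC(=O)O[C@@H]3C | intermediate
16 | lithium 2-[(5R,6R,7R)-7-[(1R)-1-hydroxyethyl]-2,2-dimethyl-1,3-dioxaspiro[4.4]nonan-6-yl]acetate | CC1(C)OC[C@@]2(O1)CC[C@@H]([C@@H](C)O)[C@H]2CC(=O)[O-].[Li+] | intermediate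
17 | 2-[(5R,6R,7R)-7-acetyl-2,2-dimethyl-1,3-dioxaspiro[4.4]nonan-6-yl]acetic acid | CC1(C)OC[C@@]2(O1)CC[C@@H](C(C)=O)[C@H]2CC(=O)O | intermediate
18 | (S,E)-pent-3-en-2-ol | C/C=C/[C@H](C)O | starting material
19 | (2S,3E)-pent-3-en-2-yl 2-[(5R,6R,7R)-7-acetyl-2,2-dimethyl-1,3-dioxaspiro[4.4]nonan-6-yl]acetate | CC1(C)OC[C@@]2(O1)CC[C@@H](C(C)=O)[C@H]2CC(=O)O[C@@H](C)/C=C/C | intermediate
20 | 5-bromo-2-methylpent-2-ene | CC(C)=CCCBr | starting material
21 | (4-methylpent-3-en-1-yl)triphenylphosphonium bromide | CC(C)=CCC[P+](c1ccccc1)(c1ccccc1)c1ccccc1.[Br-] | intermediate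
22 | (4-methylpent-3-en-1-ylidene)triphenylphosphorane | CC(C)=CCC=P(c1ccccc1)(c1ccccc1)c1ccccc1 | intermediate
23 | (2S,3E)-pent-3-en-2-yl 2-[(5R,6R,7R)-2,2-dimethyl-7-[(2Z)-6-methylhepta-2,5-dien-2-yl]-1,3-dioxaspiro[4.4]nonan-6-yl]acetate | CC1(C)OC[C@@]2(O1)CC[C@@H](/C(C)=C\CC=C(C)C)[C@H]2CC(=O)O[C@@H](C)/C=C/C | intermediate
24 | (E)-trimethylsilyl ketene acetal of 23 (ring A carbon C5 trans to OSiMe3) | CC1(C)OC[C@@]2(O1)CC[C@@H](/C(C)=C\CC=C(C)C)[C@H]2/C=C(/O[Si](C)(C)C)O[C@@H](C)/C=C/C | intermediate
25 | trimethylsilyl ester of acid 26 | CC1(C)OC[C@@]2(O1)CC[C@@H](/C(C)=C\CC=C(C)C)[C@H]2[C@H]([C@H](C)/C=C/C)C(=O)O[Si](C)(C)C | intermediate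
26 | (2S,3R,4E)-2-[(5R,6S,7R)-2,2-dimethyl-7-[(2Z)-6-methylhepta-2,5-dien-2-yl]-1,3-dioxaspiro[4.4]nonan-6-yl]-3-methylhex-4-enoic acid | CC1(C)OC[C@@]2(O1)CC[C@@H](/C(C)=C\CC=C(C)C)[C@H]2[C@H]([C@H](C)/C=C/C)C(=O)O | intermediate
27 | (2S,3R,4E)-2-[(5R,6S,7R)-2,2-dimethyl-7-[(2Z)-6-methylhepta-2,5-dien-2-yl]-1,3-dioxaspiro[4.4]nonan-6-yl]-3-methylhex-4-enoyl chloride | CC1(C)OC[C@@]2(O1)CC[C@@H](/C(C)=C\CC=C(C)C)[C@H]2[C@H]([C@H](C)/C=C/C)C(=O)Cl | intermediate
28 | (2S,3R,4E)-2-[(5R,6S,7R)-2,2-dimethyl-7-[(2Z)-6-methylhepta-2,5-dien-2-yl]-1,3-dioxaspiro[4.4]nonan-6-yl]-N-methoxy-N,3-dimethylhex-4-enamide | CC1(C)OC[C@@]2(O1)CC[C@@H](/C(C)=C\CC=C(C)C)[C@H]2[C@H]([C@H](C)/C=C/C)C(=O)N(C)OC | intermediate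
29 | (4S,5R,6E)-4-[(5R,6S,7R)-2,2-dimethyl-7-[(2Z)-6-methylhepta-2,5-dien-2-yl]-1,3-dioxaspiro[4.4]nonan-6-yl]-5-methylocta-1,6-dien-3-one | CC1(C)OC[C@@]2(O1)CC[C@@H](/C(C)=C\CC=C(C)C)[C@H]2[C@H]([C@H](C)/C=C/C)C(=O)C=C | intermediate
30 | (4R,5S)-5-[(5R,6S,7R)-2,2-dimethyl-7-[(2Z)-6-methylhepta-2,5-dien-2-yl]-1,3-dioxaspiro[4.4]nonan-6-yl]-4-methylcyclopent-2-en-1-one | CC1(C)OC[C@@]2(O1)CC[C@@H](/C(C)=C\CC=C(C)C)[C@H]2[C@H]3C(=O)C=C[C@H]3C | intermediate
31 | (4R,5S)-5-[(1S,2R,5R)-2-hydroxy-2-(hydroxymethyl)-5-[(2Z)-6-methylhepta-2,5-dien-2-yl]cyclopentyl]-4-methylcyclopent-2-en-1-one | OC[C@@]1(O)CC[C@@H](/C(C)=C\CC=C(C)C)[C@H]1[C@H]1C(=O)C=C[C@H]1C | intermediate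
32 | [(1R,2S,3R)-1-hydroxy-3-[(2Z)-6-methylhepta-2,5-dien-2-yl]-2-[(1S,5R)-5-methyl-2-oxocyclopent-3-en-1-yl]cyclopentyl]methyl acetate | CC(=O)OC[C@@]1(O)CC[C@@H](/C(C)=C\CC=C(C)C)[C@H]1[C@H]1C(=O)C=C[C@H]1C | target

## Step count and least certain steps

Total step count: 22. Longest linear sequence: 21 steps (steps 1–14 and 16–22); step 15 is a one-step side branch.

**Step 5 (key step).** The most likely failure is poor facial selectivity in the alkene insertion, i.e. incomplete exo placement of the C1 silyl ether. With a methyl-capped alkyne the steric difference between the exo and endo arrangements is modest, and the wrong C5 epimer has to be removed before step 9. Fallback: setting out from alcohol 5, the oxygen would be capped with the larger tert-butyldiphenylsilyl group (t-BuPh2SiCl, imidazole) to give (R)-tert-butyl(oct-1-en-6-yn-3-yloxy)diphenylsilane F1, whose bulk should sharpen the exo preference. The same cobalt-mediated cycloaddition would give (5R,6R)-6-[(tert-butyldiphenylsilyl)oxy]-2-methylbicyclo[3.3.0]oct-1-en-3-one F2, hydrogenation (1R,2R,5R,6R)-6-[(tert-butyldiphenylsilyl)oxy]-2-methylbicyclo[3.3.0]octan-3-one F3, and Baeyer–Villiger oxidation (1R,4aR,5R,7aR)-5-[(tert-butyldiphenylsilyl)oxy]-1-methylhexahydrocyclopenta[c]pyran-3(1H)-one F4. Desilylation with Bu4NF buffered by AcOH would rejoin the route at alcohol 11.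

**Step 16.** The most likely failure is incomplete Z selectivity in oxaphosphetane formation, because a methyl ketone discriminates its two substituents less well than an aldehyde; a second concern is partial epimerisation at C4 through enolisation by the basic ylide. Fallback (Horner–Wittig olefination through separable adducts): setting out from ketone 19, lithiated (4-methylpent-3-en-1-yl)diphenylphosphine oxide F5 (from salt 21 with aqueous NaOH, then n-BuLi, THF, −78 °C) would add to the ketone. The β-hydroxy phosphine oxides are stable and separable, and (2S,3E)-pent-3-en-2-yl 2-[(5R,6R,7R)-7-[(2S,3R)-3-(diphenylphosphoryl)-2-hydroxy-6-methylhept-5-en-2-yl]-2,2-dimethyl-1,3-dioxaspiro[4.4]nonan-6-yl]acetate F6 (or its twin epimeric at both new centres, which has the same relative configuration) would undergo stereospecific syn elimination with NaH in DMF to give only the Z alkene, returning to the route at 23.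

**Step 19.** The most likely failure is slow addition to the very hindered amide (its α-carbon carries two branched groups), which would allow base-induced N–O cleavage of the amide and, at work-up, conjugate addition of the released hydroxylamine to the new enone. Fallback: setting out from acid 26, the acid chloride 27 (made as in step 18) would be coupled with tributyl(vinyl)stannane under PhCH2Pd(PPh3)2Cl catalysis (Stille acylation). This forms the C2′–C3′ bond by oxidative addition and transmetalation rather than by nucleophilic attack on a crowded carbonyl, and leads directly to enone 29; no compound outside the list is made (F0).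

**Step 17.** The most likely failure is erosion of the ketene acetal geometry, or a boat-like transition state forced by the bulky α-substituent, either of which would give syn/anti mixtures at C1′/C5′. Fallback: setting out from keto acid 17, the ester partner would be changed to (R,Z)-pent-3-en-2-ol F7 (from commercial (R)-pent-3-yn-2-ol by semi-hydrogenation over Pd/CaCO3/Pb(OAc)2, the Lindlar catalyst). Steglich esterification would give (2R,3Z)-pent-3-en-2-yl 2-[(5R,6R,7R)-7-acetyl-2,2-dimethyl-1,3-dioxaspiro[4.4]nonan-6-yl]acetate F8, and the Wittig reaction of step 16 would give (2R,3Z)-pent-3-en-2-yl 2-[(5R,6R,7R)-2,2-dimethyl-7-[(2Z)-6-methylhepta-2,5-dien-2-yl]-1,3-dioxaspiro[4.4]nonan-6-yl]acetate F9. Deprotonation with LiN(iPr)2 in THF/DMPU, which reliably gives the (Z)-trimethylsilyl ketene acetal F10, and rearrangement through a chair in which allylic strain holds the carbinol methyl equatorial would lead to the same silyl ester 25 and, after hydrolysis, to acid 26. A Z ketene acetal with a Z alkene is again anti, and the (R,Z)-alcohol again gives C5′ (R).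

**Step 13.** The most likely failure is over-oxidation (haloform-type cleavage of the new methyl ketone by hypochlorite) or, if the oxidation is incomplete, relactonisation of remaining hydroxy acid on acidification. Fallback: setting out from lactone 15, LiAlH4 would reduce it to (1R)-1-[(5R,6R,7R)-6-(2-hydroxyethyl)-2,2-dimethyl-1,3-dioxaspiro[4.4]nonan-7-yl]ethan-1-ol F11. Dess–Martin oxidation of both hydroxyls would give 2-[(5R,6R,7R)-7-acetyl-2,2-dimethyl-1,3-dioxaspiro[4.4]nonan-6-yl]acetaldehyde F12, and NaClO2/NaH2PO4/2-methylbut-2-ene (Pinnick oxidation) would return to the route at keto acid 17.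

## Further compounds

F1 | step 5 | (R)-tert-butyl(oct-1-en-6-yn-3-yloxy)diphenylsilane | C=C[C@H](O[Si](c1ccccc1)(c1ccccc1)C(C)(C)C)CCC#CC
F2 | step 5 | (5R,6R)-6-[(tert-butyldiphenylsilyl)oxy]-2-methylbicyclo[3.3.0]oct-1-en-3-one | CC1=C2CC[C@@H](O[Si](c3ccccc3)(c3ccccc3)C(C)(C)C)[C@@H]2CC1=O
F3 | step 5 | (1R,2R,5R,6R)-6-[(tert-butyldiphenylsilyl)oxy]-2-methylbicyclo[3.3.0]octan-3-one | CC(C)(C)[Si](c1ccccc1)(c1ccccc1)O[C@@H]1CC[C@@H]2[C@H]1CC(=O)[C@@H]2C
F4 | step 5 | (1R,4aR,5R,7aR)-5-[(tert-butyldiphenylsilyl)oxy]-1-methylhexahydrocyclopenta[c]pyran-3(1H)-one | CC(C)(C)[Si](c1ccccc1)(c1ccccc1)O[C@@H]1CC[C@@H]2[C@H]1CC(=O)O[C@@H]2C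
F5 | step 16 | (4-methylpent-3-en-1-yl)diphenylphosphine oxide | CC(C)=CCCP(=O)(c1ccccc1)c1ccccc1
F6 | step 16 | (2S,3E)-pent-3-en-2-yl 2-[(5R,6R,7R)-7-[(2S,3R)-3-(diphenylphosphoryl)-2-hydroxy-6-methylhept-5-en-2-yl]-2,2-dimethyl-1,3-dioxaspiro[4.4]nonan-6-yl]acetate | CC1(C)OC[C@@]2(O1)CC[C@@H]([C@](C)(O)[C@@H](CC=C(C)C)P(=O)(c1ccccc1)c1ccccc1)[C@H]2CC(=O)O[C@@H](C)/C=C/C
F0 | step 19 | none | none
F7 | step 17 | (R,Z)-pent-3-en-2-ol | C/C=C\[C@@H](C)O
F8 | step 17 | (2R,3Z)-pent-3-en-2-yl 2-[(5R,6R,7R)-7-acetyl-2,2-dimethyl-1,3-dioxaspiro[4.4]nonan-6-yl]acetate | CC1(C)OC[C@@]2(O1)CC[C@@H](C(C)=O)[C@H]2CC(=O)O[C@H](C)/C=C\C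
F9 | step 17 | (2R,3Z)-pent-3-en-2-yl 2-[(5R,6R,7R)-2,2-dimethyl-7-[(2Z)-6-methylhepta-2,5-dien-2-yl]-1,3-dioxaspiro[4.4]nonan-6-yl]acetate | CC1(C)OC[C@@]2(O1)CC[C@@H](/C(C)=C\CC=C(C)C)[C@H]2CC(=O)O[C@H](C)/C=C\C
F10 | step 17 | (Z)-trimethylsilyl ketene acetal of F9 (ring A carbon C5 cis to OSiMe3) | CC1(C)OC[C@@]2(O1)CC[C@@H](/C(C)=C\CC=C(C)C)[C@H]2/C=C(\O[Si](C)(C)C)O[C@H](C)/C=C\C
F11 | step 13 | (1R)-1-[(5R,6R,7R)-6-(2-hydroxyethyl)-2,2-dimethyl-1,3-dioxaspiro[4.4]nonan-7-yl]ethan-1-ol | CC1(C)OC[C@@]2(O1)CC[C@@H]([C@@H](C)O)[C@H]2CCO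
F12 | step 13 | 2-[(5R,6R,7R)-7-acetyl-2,2-dimethyl-1,3-dioxaspiro[4.4]nonan-6-yl]acetaldehyde | CC1(C)OC[C@@]2(O1)CC[C@@H](C(C)=O)[C@H]2CC=O
A1 | alternative 1 | (1R,2R,3R)-3-[(2Z)-6-methylhepta-2,5-dien-2-yl]-1-[(phenylsulfanyl)methyl]-2-[(1Z)-prop-1-en-1-yl]cyclopentan-1-ol | c1ccccc1SC[C@@]2(O)CC[C@@H](/C(C)=C\CC=C(C)C)[C@H]2/C=C\C
A2 | alternative 1 | (4R,5S)-5-[(1S,2R,5R)-2-hydroxy-5-[(2Z)-6-methylhepta-2,5-dien-2-yl]-2-[(phenylsulfanyl)methyl]cyclopentyl]-4-methylcyclopent-2-en-1-one | c1ccccc1SC[C@@]2(O)CC[C@@H](/C(C)=C\CC=C(C)C)[C@H]2[C@H]3C(=O)C=C[C@H]3C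
A3 | alternative 2 | acyclic iodo ketone: (5Z)-4-(2-iodoethyl)-1-[(4-methoxybenzyl)oxy]-5,9-dimethyl-3-(7-methyl-1,4-dioxaspiro[4.4]nonan-6-yl)deca-5,8-dien-2-one, configured as in the target | COc1ccc(COCC(=O)[C@H]([C@H]2C3(OCCO3)CC[C@H]2C)[C@@H](CCI)/C(C)=C\CC=C(C)C)cc1
A4 | alternative 2 | ring A tertiary alcohol with PMB-protected C6 and ring B as its saturated ethylene ketal | COc1ccc(COC[C@@]2(O)CC[C@@H](/C(C)=C\CC=C(C)C)[C@H]2[C@H]3C4(OCCO4)CC[C@H]3C)cc1
A5 | alternative 3 | cross-conjugated dienone with (E)-ethylidene at C1′ and (E)-2-(trimethylsilyl)vinyl on C2′, diol as acetonide | CC1(C)OC[C@@]2(O1)CC[C@@H](/C(C)=C\CC=C(C)C)[C@H]2/C(=C\C)C(=O)/C=C/[Si](C)(C)C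
A6 | alternative 3 | acetonide of the deacetyl target (identical with 30) | CC1(C)OC[C@@]2(O1)CC[C@@H](/C(C)=C\CC=C(C)C)[C@H]2[C@H]3C(=O)C=C[C@H]3C
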